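**Plan**

- Retrosynthesis: (i) cut the CH2–CH2 link between the two rings (made as a C=C by Horner–Wadsworth–Emmons olefination, then saturated with diimide); (ii) cut both ring bonds C-1–C-6 (acyl–CH2) and C-3–C-4 (β-carbon–CMe2) of the cyclohexenone in one [3+3] event; (iii) cut O–C-3 of the dioxane (SN2) and the tertiary C-6–OO bond (epoxide perhydrolysis).
- Enabling feature: in the cyclohexenone ring (C-1 = C=O, C-2 = CMe, C-3, C-4 = CMe2, C-5, C-6) the α-CH2 C-6 and the gem-dimethyl carbon C-4 are 1,3-related across C-5, so C-4/C-5/C-6 is an opened 1,1-dimethylcyclopropane. C-1/C-2/C-3 is a tigloyl unit. The tertiary cation that ring opening leaves at C-4 is what attacks C-3.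
- Forward order: the cyclohexenone ring arises first (step 2) and becomes phosphonate 7. Separately an acyclic C9 chain is built and the 1,2-dioxane closes (step 10). The fragments are joined in step 14 and the link is saturated in step 15. The ring-forming event is run early on two C5 pieces because its Lewis acid would not spare an O–O bond.
- Stereochemistry: the α-methyl carbon and dioxane C-3 come from an anti-selective tartrate crotylboration, with C-3 inverted in the SN2 peroxide closure (anti becomes syn). Dioxane C-6 comes from a catalytic asymmetric Corey–Chaykovsky epoxidation followed by invertive perhydrolysis. Because two independent reagent-controlled steps are used, the minor enantiomer of each ends up in a separable diastereomer.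

Key step: step 2

Remark: the (R,R)-tartrate crotylboronate is taken to add to the Si face of 9, and the antipode of the epoxidation catalyst in step 8 is the one that gives the 2R oxirane; if either sense proves opposite on a model, the other antipode of that reagent is used and nothing else changes.

**Route**

Step 1
Reactants: 1 1,3-dibromo-2,2-dimethylpropane
Product: 2 1,1-dimethylcyclopropane
Conditions: Zn dust, EtOH/H2O, reflux; product (b.p. 21 °C) distilled into a −78 °C trap
Reagents that add atoms: none
Why: Zinc-mediated 1,3-debromination (Gustavson cyclopropane synthesis) of a 1,3-dihalide with a neopentyl centre, where no elimination can compete, should give the hydrocarbon cleanly; no stereocentre is involved.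

Step 2
Reactants: 2 1,1-dimethylcyclopropane; 3 (2E)-2-methylbut-2-enoyl chloride (tigloyl chloride)
Product: 5 2,3,4,4-tetramethylcyclohex-2-en-1-one, via chloroketone 4 (not isolated)
Conditions: AlCl3 (1.2 equiv), CH2Cl2, −78 °C; 2 (2.5 equiv) added to pre-formed 3·AlCl3; then → rt
Reagents that add atoms: none
Why: Proposed new method: the acylium ion from 3 and AlCl3 should attack an unsubstituted CH2 corner of 2 and cleave the strained CH2–CMe2 σ-bond, because only this cleavage puts the positive charge on a tertiary carbon; chloride return gives 4 (this forms the C-1–C-6 bond), and re-ionisation of 4 lets the tertiary cation at C-4 attack the β-carbon C-3 of the s-trans enone (as its enol or aluminium 2-oxydiene), which forms the C-3–C-4 bond and an oxyallyl cation that loses the C-3 proton as HCl. The closest known reaction types are the Friedel–Crafts acylation of alkylcyclopropanes, which opens the ring toward the more substituted carbon to γ-chloro ketones, the acid-mediated homo-Nazarov cyclisation of alkenyl cyclopropyl ketones to cyclohex-2-enones, and the one-pot acylation/Nazarov route from such acyl chlorides and alkenes to cyclopentenones, of which this is the homologue; new is their merger, by which a simple cyclopropane σ-bond accepts the whole enoyl unit. The six-membered ring closes in a 6-endo-trig cation–olefin mode, and the release of cyclopropane strain pays for the first bond. No stereocentre arises, since C-4 is an achiral quaternary carbon and the E geometry of 3 disappears in the tetrasubstituted ring alkene. The step needs regioselective ring opening, secured by the gem-dimethyl group, and C–C closure in preference to chloride capture, proton loss or O-closure to a dihydrofuran (Cloke–Wilson type); these diversions are expected to be reversible under the Lewis acid, whereas deprotonation to the conjugated enone 5 is not, so 5 should be the thermodynamic sink.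

Step 3
Reactants: 5 2,3,4,4-tetramethylcyclohex-2-en-1-one
Product: 6 3-(bromomethyl)-2,4,4-trimethylcyclohex-2-en-1-one
Conditions: NBS (1.05 equiv), AIBN (cat.), PhCF3, 80 °C
Reagents that add atoms: N-bromosuccinimide, O=C1CCC(=O)N1Br
Why: Wohl–Ziegler bromination should take hydrogen from the C-3 methyl group, because that radical is delocalised through C-2=C-3 into the carbonyl group (the vinylogous γ-position, whose ring counterpart C-4 is quaternary), whereas the radical from the C-2 methyl group is only cross-conjugated.

Step 4
Reactants: 6 3-(bromomethyl)-2,4,4-trimethylcyclohex-2-en-1-one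
Product: 7 diethyl [(2,6,6-trimethyl-3-oxocyclohex-1-en-1-yl)methyl]phosphonate
Conditions: P(OEt)3 (neat), 130 °C
Reagents that add atoms: triethyl phosphite, CCOP(OCC)OCC
Why: Michaelis–Arbuzov reaction of a primary allylic bromide; the hindered enone carbonyl is not expected to divert the phosphite.

Step 5
Reactants: 8 hex-5-en-2-one
Product: 9 4-oxopentanal
Conditions: O3, CH2Cl2, −78 °C; then Me2S, → rt; used at once
Reagents that add atoms: ozone, [O-][O+]=O
Why: Ozonolysis with reductive work-up cleaves the terminal alkene to the aldehyde and leaves the ketone alone.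

Step 6
Reactants: 9 4-oxopentanal
Product: 10 (5R,6S)-5-hydroxy-6-methyloct-7-en-2-one
Conditions: diisopropyl (R,R)-tartrate (E)-crotylboronate, 4 Å MS, toluene, −78 °C; aqueous work-up
Reagents that add atoms: diisopropyl (4R,5R)-2-[(2E)-but-2-en-1-yl]-1,3,2-dioxaborolane-4,5-dicarboxylate, CC(C)OC(=O)[C@@H]1OB(C/C=C/C)O[C@H]1C(=O)OC(C)C
Why: Tartrate-controlled asymmetric crotylboration (Roush crotylboration) through a closed chair transition state: the E geometry of the reagent sets the anti relation of methyl and hydroxyl, the (R,R)-tartrate directs addition to the Si face of the aldehyde (5R,6S), and the ketone does not react at −78 °C.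

Step 7
Reactants: 10 (5R,6S)-5-hydroxy-6-methyloct-7-en-2-one
Product: 11 (3S,4R)-3-methyl-7-oxooct-1-en-4-yl methanesulfonate
Conditions: MsCl, Et3N, CH2Cl2, −10 °C; used without delay
Reagents that add atoms: methanesulfonyl chloride, CS(=O)(=O)Cl
Why: O-Sulfonylation breaks no bond at carbon, so the configuration is kept and the carbinol carbon becomes the electrophile for the later peroxide ring closure.

Step 8
Reactants: 11 (3S,4R)-3-methyl-7-oxooct-1-en-4-yl methanesulfonate
Product: 12 (3S,4R)-3-methyl-6-[(2R)-2-methyloxiran-2-yl]hex-1-en-4-yl methanesulfonate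
Conditions: Me3S(O)Cl, NaH, THF (ylide pre-formed, NaCl filtered off); La–Li3–tris(binaphthoxide) (5 mol %, antipode as in the remark), (2,4,6-(MeO)3C6H2)3P=O (5 mol %), 5 Å MS, THF, rt
Reagents that add atoms: trimethylsulfoxonium chloride, C[S+](C)(C)=O.[Cl-]
Why: Catalytic asymmetric Corey–Chaykovsky epoxidation of a methyl ketone, in which the heterobimetallic catalyst chooses the carbonyl face and so sets the quaternary epoxide carbon as R independently of the remote stereocentres; the weakly basic ylide and the iodide-free medium should leave the secondary mesylate untouched.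

Step 9
Reactants: 12 (3S,4R)-3-methyl-6-[(2R)-2-methyloxiran-2-yl]hex-1-en-4-yl methanesulfonate
Product: 13 (3S,4R,7S)-7-hydroperoxy-8-hydroxy-3,7-dimethyloct-1-en-4-yl methanesulfonate
Conditions: anhydrous H2O2 in Et2O (excess), phosphomolybdic acid (cat.), rt
Reagents that add atoms: hydrogen peroxide, OO
Why: Molybdenum-catalysed perhydrolysis of a 2,2-disubstituted epoxide should open the ring at the tertiary carbon with inversion, which gives the tertiary hydroperoxide as the 7S isomer and frees the primary hydroxyl group; the mesylate and the vinyl group are inert to acidic H2O2.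

Step 10
Reactants: 13 (3S,4R,7S)-7-hydroperoxy-8-hydroxy-3,7-dimethyloct-1-en-4-yl methanesulfonate
Product: 14 [(3S,6S)-6-[(2S)-but-3-en-2-yl]-3-methyl-1,2-dioxan-3-yl]methanol
Conditions: KOtBu (1.05 equiv), 18-crown-6, THF, 0 °C
Reagents that add atoms: none
Why: Intramolecular SN2 alkylation of the hydroperoxide anion (6-exo-tet closure), selective because the hydroperoxide is about four pKa units more acidic than the primary alcohol; inversion at the mesylate carbon turns the anti pair from step 6 into the syn arrangement of the target.

Step 11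
Reactants: 14 [(3S,6S)-6-[(2S)-but-3-en-2-yl]-3-methyl-1,2-dioxan-3-yl]methanol
Product: 16 (2R)-2-[(3S,6S)-6-(hydroxymethyl)-6-methyl-1,2-dioxan-3-yl]propanoic acid, via aldehyde 15 (not isolated)
Conditions: O3, CH2Cl2, −78 °C; Me2S; then NaClO2, NaH2PO4, 2-methylbut-2-ene, t-BuOH/H2O, 0 °C → rt
Reagents that add atoms: ozone, [O-][O+]=O; sodium chlorite, [Na+].[O-]Cl=O
Why: Ozonolysis followed by Pinnick oxidation turns the vinyl group into the carboxyl group in a medium that is never basic, so the α-stereocentre of the β-peroxy aldehyde should neither epimerise nor open the ring by retro-oxa-Michael elimination; the dialkyl peroxide and the primary alcohol are inert to both oxidants.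

Step 12
Reactants: 16 (2R)-2-[(3S,6S)-6-(hydroxymethyl)-6-methyl-1,2-dioxan-3-yl]propanoic acid
Product: 17 methyl (2R)-2-[(3S,6S)-6-(hydroxymethyl)-6-methyl-1,2-dioxan-3-yl]propanoate
Conditions: TMSCHN2, MeOH/toluene, 0 °C
Reagents that add atoms: (trimethylsilyl)diazomethane, C[Si](C)(C)C=[N+]=[N-]
Why: Diazoalkane esterification of the acid under neutral conditions leaves the alcohol, the peroxide and the α-stereocentre untouched.

Step 13
Reactants: 17 methyl (2R)-2-[(3S,6S)-6-(hydroxymethyl)-6-methyl-1,2-dioxan-3-yl]propanoate
Product: 18 methyl (2R)-2-[(3S,6S)-6-formyl-6-methyl-1,2-dioxan-3-yl]propanoate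
Conditions: Dess–Martin periodinane, CH2Cl2, 0 °C → rt
Reagents that add atoms: none
Why: Dess–Martin oxidation of the primary alcohol; the aldehyde carbon sits on a quaternary centre, so it can neither enolise nor epimerise.

Step 14
Reactants: 7 diethyl [(2,6,6-trimethyl-3-oxocyclohex-1-en-1-yl)methyl]phosphonate; 18 methyl (2R)-2-[(3S,6S)-6-formyl-6-methyl-1,2-dioxan-3-yl]propanoate
Product: 19 methyl (2R)-2-[(3S,6S)-6-methyl-6-[(E)-2-(2,6,6-trimethyl-3-oxocyclohex-1-en-1-yl)ethenyl]-1,2-dioxan-3-yl]propanoate
Conditions: 7, NaH (1.0 equiv), THF, 0 °C; then 18, −20 °C → rt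
Reagents that add atoms: none
Why: Horner–Wadsworth–Emmons olefination with the vinylogous β-keto phosphonate anion, which reacts at the carbon next to phosphorus and should give the E alkene (either geometry serves, since the bond is reduced next); no free base is left over, so the β-peroxy ester and the C-3 hydrogen of the dioxane should survive.

Step 15
Reactants: 19 methyl (2R)-2-[(3S,6S)-6-methyl-6-[(E)-2-(2,6,6-trimethyl-3-oxocyclohex-1-en-1-yl)ethenyl]-1,2-dioxan-3-yl]propanoate
Product: 20 methyl (2R)-2-[(3S,6R)-6-methyl-6-[2-(2,6,6-trimethyl-3-oxocyclohex-1-en-1-yl)ethyl]-1,2-dioxan-3-yl]propanoate (methyl diacarnoate A)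
Conditions: KO2C–N=N–CO2K (excess, in portions), AcOH, MeOH/CH2Cl2, 0 °C → rt
Reagents that add atoms: none
Why: Diimide reduction transfers H2 in a concerted syn fashion to the disubstituted C=C and should leave the O–O bond, the ester and the tetrasubstituted, electron-poor ring alkene alone, which is the usual way to saturate an alkene in a peroxide.

**Compound list**

1 | 1,3-dibromo-2,2-dimethylpropane | BrCC(C)(C)CBr | starting material
2 | 1,1-dimethylcyclopropane | CC1(C)CC1 | intermediate
3 | (2E)-2-methylbut-2-enoyl chloride (tigloyl chloride) | C/C=C(\C)C(Cl)=O | starting material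
4 | (2E)-7-chloro-3,7-dimethyloct-2-en-4-one | C/C=C(\C)C(=O)CCC(C)(C)Cl | intermediate (not isolated)
5 | 2,3,4,4-tetramethylcyclohex-2-en-1-one | CC1=C(C)C(C)(C)CCC1=O | intermediate
6 | 3-(bromomethyl)-2,4,4-trimethylcyclohex-2-en-1-one | CC1=C(CBr)C(C)(C)CCC1=O | intermediate
7 | diethyl [(2,6,6-trimethyl-3-oxocyclohex-1-en-1-yl)methyl]phosphonate | CCOP(=O)(CC1=C(C)C(=O)CCC1(C)C)OCC | intermediate
8 | hex-5-en-2-one | CC(=O)CCC=C | starting material
9 | 4-oxopentanal | CC(=O)CCC=O | intermediate
10 | (5R,6S)-5-hydroxy-6-methyloct-7-en-2-one | C=C[C@H](C)[C@H](O)CCC(C)=O | intermediate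
11 | (3S,4R)-3-methyl-7-oxooct-1-en-4-yl methanesulfonate | C=C[C@H](C)[C@H](OS(C)(=O)=O)CCC(C)=O | intermediate
12 | (3S,4R)-3-methyl-6-[(2R)-2-methyloxiran-2-yl]hex-1-en-4-yl methanesulfonate | C=C[C@H](C)[C@H](OS(C)(=O)=O)CC[C@]1(C)CO1 | intermediate
13 | (3S,4R,7S)-7-hydroperoxy-8-hydroxy-3,7-dimethyloct-1-en-4-yl methanesulfonate | C=C[C@H](C)[C@H](OS(C)(=O)=O)CC[C@@](C)(CO)OO | intermediate
14 | [(3S,6S)-6-[(2S)-but-3-en-2-yl]-3-methyl-1,2-dioxan-3-yl]methanol | C=C[C@H](C)[C@@H]1CC[C@@](C)(CO)OO1 | intermediate
15 | (2R)-2-[(3S,6S)-6-(hydroxymethyl)-6-methyl-1,2-dioxan-3-yl]propanal | O=C[C@H](C)[C@@H]1CC[C@@](C)(CO)OO1 | intermediate (not isolated)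
16 | (2R)-2-[(3S,6S)-6-(hydroxymethyl)-6-methyl-1,2-dioxan-3-yl]propanoic acid | OC(=O)[C@H](C)[C@@H]1CC[C@@](C)(CO)OO1 | intermediate
17 | methyl (2R)-2-[(3S,6S)-6-(hydroxymethyl)-6-methyl-1,2-dioxan-3-yl]propanoate | COC(=O)[C@H](C)[C@@H]1CC[C@@](C)(CO)OO1 | intermediate
18 | methyl (2R)-2-[(3S,6S)-6-formyl-6-methyl-1,2-dioxan-3-yl]propanoate | COC(=O)[C@H](C)[C@@H]1CC[C@@](C)(C=O)OO1 | intermediate
19 | methyl (2R)-2-[(3S,6S)-6-methyl-6-[(E)-2-(2,6,6-trimethyl-3-oxocyclohex-1-en-1-yl)ethenyl]-1,2-dioxan-3-yl]propanoate | COC(=O)[C@H](C)[C@@H]1CC[C@@](C)(/C=C/C2=C(C)C(=O)CCC2(C)C)OO1 | intermediate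
20 | methyl (2R)-2-[(3S,6R)-6-methyl-6-[2-(2,6,6-trimethyl-3-oxocyclohex-1-en-1-yl)ethyl]-1,2-dioxan-3-yl]propanoate (methyl diacarnoate A) | COC(=O)[C@H](C)[C@@H]1CC[C@@](C)(CCC2=C(C)C(=O)CCC2(C)C)OO1 | target

**Step count and risks**

Total steps: 15. Longest linear sequence: 11 steps (8 to 20, steps 5–15); the cyclohexenone branch (steps 1–4) joins at step 14.

Step 2 (Proposed new method). What may go wrong: after the acylative ring opening the tertiary cation may be diverted faster than it closes the ring. Possible diversions are chloride return without re-ionisation, proton loss followed by isomerisation to a cross-conjugated dienone that closes to a five-membered ring in a Nazarov reaction, and O-closure to a dihydrofuran; the cyclopropane may also be isomerised by HCl/AlCl3 before it is acylated. The fallback uses known chemistry, makes the two ring bonds in separate operations and forms C-3–C-4 by a radical instead of a cation; it sets out from 3 and comes back at 5. Acylation of N,O-dimethylhydroxylamine hydrochloride with 3 (pyridine, CH2Cl2) gives the Weinreb amide (2E)-N-methoxy-N,2-dimethylbut-2-enamide F1. Addition of (3-methylbut-3-en-1-yl)magnesium bromide (from 4-bromo-2-methylbut-1-ene) gives the dienone (2E)-3,7-dimethylocta-2,7-dien-4-one F2. Metal-hydride hydrogen-atom transfer (Fe(acac)3, PhSiH3, EtOH) generates the tertiary radical, which should close 6-endo onto the enone β-carbon to give 2,3,4,4-tetramethylcyclohexan-1-one F3. The more substituted silyl enol ether trimethyl[(2,3,4,4-tetramethylcyclohex-1-en-1-yl)oxy]silane F4 (TMSCl, NaI, Et3N, MeCN) and Saegusa–Ito oxidation (Pd(OAc)2) then give 5.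

Step 10. What may go wrong: E2 elimination of the secondary sulfonate toward the allylic hydrogen, or base-induced Kornblum–DeLaMare fragmentation of the dioxane once formed, may outrun the 6-exo-tet displacement. The fallback forms the O–C-3 bond by conjugate addition instead of substitution; it sets out from 9 and comes back at 17. Wittig olefination of 9 with methyl 2-(triphenylphosphoranylidene)propanoate gives methyl (2E)-2-methyl-6-oxohept-2-enoate F5. The asymmetric Corey–Chaykovsky epoxidation of step 8 gives methyl (2E)-2-methyl-5-[(2R)-2-methyloxiran-2-yl]pent-2-enoate F6. Perhydrolysis as in step 9 gives methyl (2E,6S)-6-hydroperoxy-7-hydroxy-2,6-dimethylhept-2-enoate F7. A 6-exo-trig oxa-Michael addition (Et2NH, CF3CH2OH) closes the dioxane to 17. In this variant only the quaternary centre is reagent-controlled, so 17 would have to be separated from its epimers at C-3 and the α-carbon.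

Step 14. What may go wrong: steric retardation of the addition of the hindered phosphonate anion to the neopentyl-type aldehyde, with reaction at the ring α-carbon or base-induced retro-oxa-Michael opening of the β-peroxy ester taking over. The fallback uses a Lewis-acid aldol instead of an anionic olefination; it sets out from 5 (and uses 18) and comes back at 19. Thermodynamic silylation of 5 (TBSOTf, Et3N, CH2Cl2) gives the extended dienol ether tert-butyl(dimethyl)[(2,4,4-trimethyl-3-methylidenecyclohex-1-en-1-yl)oxy]silane F8. A vinylogous Mukaiyama aldol addition to 18 (BF3·OEt2, CH2Cl2, −78 °C) gives methyl (2R)-2-[(3S,6S)-6-[1-hydroxy-2-(2,6,6-trimethyl-3-oxocyclohex-1-en-1-yl)ethyl]-6-methyl-1,2-dioxan-3-yl]propanoate F9 as a mixture of carbinol epimers. Dehydration with the Burgess reagent gives 19.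

**Further compounds**

F1 | step 2 | (2E)-N-methoxy-N,2-dimethylbut-2-enamide | C/C=C(\C)C(=O)N(C)OC
F2 | step 2 | (2E)-3,7-dimethylocta-2,7-dien-4-one | C/C=C(\C)C(=O)CCC(C)=C
F3 | step 2 | 2,3,4,4-tetramethylcyclohexan-1-one | CC1C(C)C(C)(C)CCC1=O
F4 | step 2 | trimethyl[(2,3,4,4-tetramethylcyclohex-1-en-1-yl)oxy]silane | CC1=C(O[Si](C)(C)C)CCC(C)(C)C1C
F5 | step 10 | methyl (2E)-2-methyl-6-oxohept-2-enoate | COC(=O)/C(C)=C/CCC(C)=O
F6 | step 10 | methyl (2E)-2-methyl-5-[(2R)-2-methyloxiran-2-yl]pent-2-enoate | COC(=O)/C(C)=C/CC[C@]1(C)CO1
F7 | step 10 | methyl (2E,6S)-6-hydroperoxy-7-hydroxy-2,6-dimethylhept-2-enoate | COC(=O)/C(C)=C/CC[C@@](C)(CO)OO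
F8 | step 14 | tert-butyl(dimethyl)[(2,4,4-trimethyl-3-methylidenecyclohex-1-en-1-yl)oxy]silane | CC1=C(O[Si](C)(C)C(C)(C)C)CCC(C)(C)C1=C
F9 | step 14 | methyl (2R)-2-[(3S,6S)-6-[1-hydroxy-2-(2,6,6-trimethyl-3-oxocyclohex-1-en-1-yl)ethyl]-6-methyl-1,2-dioxan-3-yl]propanoate | COC(=O)[C@H](C)[C@@H]1CC[C@@](C)(C(O)CC2=C(C)C(=O)CCC2(C)C)OO1
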